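## Retrosynthetic overview

1. Ring C is the only lasting ring that is built, since rings A and B are bought. It is closed last by forming O1–C2: once the MOM groups fall off, the freed 2'-phenol attacks the benzylic carbon of an (αR,βS)-chalcone epoxide.
2. The oxirane is formed first and consumed later. It comes from the (E)-chalcone by poly-L-leucine-catalysed nucleophilic epoxidation, which fixes C3 and leaves the prenyl alkenes alone.
3. The key C–C disconnection is Cα=Cβ of the chalcone. This is a Claisen–Schmidt aldol condensation of tris-MOM 3,5-diprenylphloroacetophenone with 4-(methoxymethoxy)benzaldehyde.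
4. The ketone goes back to phloroacetophenone by double C-prenylation with prenyl bromide followed by MOM protection. The aldehyde goes back to 4-hydroxybenzaldehyde.

Assumption: the SMILES encodes the natural (2R,3R)-trans isomer, and MOMCl, poly-L-leucine, urea–hydrogen peroxide and DBU are bought as reagents.

## Route

Step 1
Reactants: 1 2,4,6-trihydroxyacetophenone (phloroacetophenone); 2 prenyl bromide (1-bromo-3-methylbut-2-ene)
Product: 4 1-[2,4,6-trihydroxy-3,5-bis(3-methylbut-2-en-1-yl)phenyl]ethanone, via monoprenyl ketone 3 (not isolated)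
Conditions: 2 (2.1 equiv), KOH (2.2 equiv), degassed H2O, N2, 0 °C to rt, 3 h; 1 M HCl to pH 3; chromatography
Reagents that add atoms: prenyl bromide (compound 2), CC(C)=CCBr
Why: This is the C-alkylation of an acylphloroglucinol phenolate (an ambident vinylogous enolate, SN2 on the allylic bromide), in which water solvates the oxygens so that the soft bromide is taken up by the two free ring carbons one after the other, and no stereocentre is formed.

Step 2
Reactants: 4 1-[2,4,6-trihydroxy-3,5-bis(3-methylbut-2-en-1-yl)phenyl]ethanone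
Product: 6 1-[2-hydroxy-4,6-bis(methoxymethoxy)-3,5-bis(3-methylbut-2-en-1-yl)phenyl]ethanone, via 4-O-MOM ether 5 (not isolated)
Conditions: MOMCl (2.3 equiv), DIPEA (3 equiv), CH2Cl2, 0 °C to rt, 4 h
Reagents that add atoms: chloromethyl methyl ether (MOMCl), COCCl
Why: Williamson-type O-alkylation under amine base protects the unchelated 4-OH and then one of the two equivalent ortho OH groups, while the last ortho OH is held in a hydrogen bond to the acetyl group and stays free.

Step 3
Reactants: 6 1-[2-hydroxy-4,6-bis(methoxymethoxy)-3,5-bis(3-methylbut-2-en-1-yl)phenyl]ethanone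
Product: 7 1-[2,4,6-tris(methoxymethoxy)-3,5-bis(3-methylbut-2-en-1-yl)phenyl]ethanone
Conditions: NaH (1.3 equiv), DMF, 0 °C, 20 min; MOMCl (1.4 equiv), 0 °C to rt, 2 h
Reagents that add atoms: chloromethyl methyl ether (MOMCl), COCCl
Why: NaH irreversibly deprotonates the chelated phenol, which is far more acidic than the methyl ketone, and the hard electrophile MOMCl alkylates the phenoxide on oxygen (Williamson ether synthesis), so that no free 2'-OH can divert the later peroxide step into Algar–Flynn–Oyamada chemistry.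

Step 4
Reactants: 8 4-hydroxybenzaldehyde
Product: 9 4-(methoxymethoxy)benzaldehyde
Conditions: MOMCl (1.3 equiv), DIPEA (1.6 equiv), CH2Cl2, 0 °C to rt, 3 h
Reagents that add atoms: chloromethyl methyl ether (MOMCl), COCCl
Why: Williamson-type O-alkylation of an acidic phenol masks the OH whose phenoxide would otherwise deactivate the aldehyde towards enolate addition.

Step 5
Reactants: 7 1-[2,4,6-tris(methoxymethoxy)-3,5-bis(3-methylbut-2-en-1-yl)phenyl]ethanone; 9 4-(methoxymethoxy)benzaldehyde
Product: 11 (E)-3-[4-(methoxymethoxy)phenyl]-1-[2,4,6-tris(methoxymethoxy)-3,5-bis(3-methylbut-2-en-1-yl)phenyl]prop-2-en-1-one, via aldol adduct 10 (not isolated)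
Conditions: 9 (1.2 equiv), KOH (50% aq., 10 equiv), EtOH, rt, 36–48 h
Reagents that add atoms: none
Why: In this Claisen–Schmidt (crossed aldol) condensation only ketone 7 can enolise and only aldehyde 9 is a good acceptor, aldol 10 loses water by E1cB to give the thermodynamically favoured E-enone, and MOM ethers and prenyl groups are inert to hydroxide.

Step 6
Reactants: 11 (E)-chalcone
Product: 12 [(2R,3S)-3-[4-(methoxymethoxy)phenyl]oxiran-2-yl][2,4,6-tris(methoxymethoxy)-3,5-bis(3-methylbut-2-en-1-yl)phenyl]methanone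
Conditions: poly-L-leucine (100 wt%), urea·H2O2 (1.5 equiv), DBU (1.5 equiv), THF, rt, 18 h; filter; ee by chiral HPLC
Reagents that add atoms: urea–hydrogen peroxide adduct, NC(N)=O.OO
Why: In the Juliá–Colonna epoxidation (asymmetric Weitz–Scheffer reaction) nucleophilic hydroperoxide attacks only the electron-poor enone and not the electron-rich prenyl alkenes, and the poly-L-leucine helix directs oxygen to the face that gives the trans (αR,βS)-epoxide, as it does for chalcone and 2'-MOM-oxychalcones, which sets the future C3 as R.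

Step 7
Reactants: 12 (2R,3S)-epoxy ketone
Product: 15 (2R,3R)-3,5,7-trihydroxy-2-(4-hydroxyphenyl)-6,8-bis(3-methylbut-2-en-1-yl)-2,3-dihydro-4H-chromen-4-one (6,8-diprenylaromadendrin), via protected benzylic methyl ether 13 (not isolated), via free benzylic methyl ether 14 (not isolated)
Conditions: HCl (ca. 1 M, from conc. aq. HCl), MeOH/THF 4:1, N2, 45 °C, 1.5 h; NaHCO3 quench; chromatography, recrystallisation
Reagents that add atoms: none
Why: Acid-catalysed solvolysis opens the oxirane at the benzylic carbon with methanol and transacetalises all four MOM groups, after which either of the two equivalent ortho phenols displaces the para-hydroxybenzylic methoxy group in an SN1-like 6-endo ring closure, so the untouched Cα–O bond carries R into C3 and C2 settles as R in the diequatorial 2,3-trans arrangement, the same result as direct inversion at Cβ.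

## Compound list

1 | 2,4,6-trihydroxyacetophenone | CC(=O)c1c(O)cc(O)cc1O | starting material
2 | prenyl bromide (1-bromo-3-methylbut-2-ene) | CC(C)=CCBr | starting material
3 | 1-[2,4,6-trihydroxy-3-(3-methylbut-2-en-1-yl)phenyl]ethanone | CC(=O)c1c(O)cc(O)c(CC=C(C)C)c1O | intermediate (not isolated)
4 | 1-[2,4,6-trihydroxy-3,5-bis(3-methylbut-2-en-1-yl)phenyl]ethanone | CC(=O)c1c(O)c(CC=C(C)C)c(O)c(CC=C(C)C)c1O | intermediate
5 | 1-[2,6-dihydroxy-4-(methoxymethoxy)-3,5-bis(3-methylbut-2-en-1-yl)phenyl]ethanone | CC(=O)c1c(O)c(CC=C(C)C)c(OCOC)c(CC=C(C)C)c1O | intermediate (not isolated)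
6 | 1-[2-hydroxy-4,6-bis(methoxymethoxy)-3,5-bis(3-methylbut-2-en-1-yl)phenyl]ethanone | CC(=O)c1c(O)c(CC=C(C)C)c(OCOC)c(CC=C(C)C)c1OCOC | intermediate
7 | 1-[2,4,6-tris(methoxymethoxy)-3,5-bis(3-methylbut-2-en-1-yl)phenyl]ethanone | CC(=O)c1c(OCOC)c(CC=C(C)C)c(OCOC)c(CC=C(C)C)c1OCOC | intermediate
8 | 4-hydroxybenzaldehyde | O=Cc1ccc(O)cc1 | starting material
9 | 4-(methoxymethoxy)benzaldehyde | COCOc1ccc(C=O)cc1 | intermediate
10 | 3-hydroxy-3-[4-(methoxymethoxy)phenyl]-1-[2,4,6-tris(methoxymethoxy)-3,5-bis(3-methylbut-2-en-1-yl)phenyl]propan-1-one (racemic) | COCOc1ccc(cc1)C(O)CC(=O)c1c(OCOC)c(CC=C(C)C)c(OCOC)c(CC=C(C)C)c1OCOC | intermediate (not isolated)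
11 | (E)-3-[4-(methoxymethoxy)phenyl]-1-[2,4,6-tris(methoxymethoxy)-3,5-bis(3-methylbut-2-en-1-yl)phenyl]prop-2-en-1-one | COCOc1ccc(/C=C/C(=O)c2c(OCOC)c(CC=C(C)C)c(OCOC)c(CC=C(C)C)c2OCOC)cc1 | intermediate
12 | [(2R,3S)-3-[4-(methoxymethoxy)phenyl]oxiran-2-yl][2,4,6-tris(methoxymethoxy)-3,5-bis(3-methylbut-2-en-1-yl)phenyl]methanone | O=C(c1c(OCOC)c(CC=C(C)C)c(OCOC)c(CC=C(C)C)c1OCOC)[C@@H]2O[C@H]2c3ccc(OCOC)cc3 | intermediate
13 | (2R)-2-hydroxy-3-methoxy-3-[4-(methoxymethoxy)phenyl]-1-[2,4,6-tris(methoxymethoxy)-3,5-bis(3-methylbut-2-en-1-yl)phenyl]propan-1-one (C3 epimers) | O=C(c1c(OCOC)c(CC=C(C)C)c(OCOC)c(CC=C(C)C)c1OCOC)[C@H](O)C(OC)c2ccc(OCOC)cc2 | intermediate (not isolated)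
14 | (2R)-2-hydroxy-3-(4-hydroxyphenyl)-3-methoxy-1-[2,4,6-trihydroxy-3,5-bis(3-methylbut-2-en-1-yl)phenyl]propan-1-one (C3 epimers) | O=C(c1c(O)c(CC=C(C)C)c(O)c(CC=C(C)C)c1O)[C@H](O)C(OC)c2ccc(O)cc2 | intermediate (not isolated)
15 | (2R,3R)-3,5,7-trihydroxy-2-(4-hydroxyphenyl)-6,8-bis(3-methylbut-2-en-1-yl)-2,3-dihydro-4H-chromen-4-one (6,8-diprenylaromadendrin) | CC(C)=CCc1c(O)c(CC=C(C)C)c2c(c1O)C(=O)[C@H](O)[C@@H](c1ccc(O)cc1)O2 | target

## Step count and risks

Total step count: 7.
Longest linear sequence: 6 (steps 1, 2, 3, 5, 6, 7). Step 4 is the side branch.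

**Step 7 (acidic deprotection and ring closure).**
- Risks: acid-induced chroman formation between a prenyl group and a neighbouring phenol, 5-exo closure at Cα, aroyl migration, and incomplete displacement of the benzylic methoxy group.
- Fallback: it sets out from 12 and returns at 15, and it separates ring closure from deprotection.
  - Treat 12 with BnSH and SnCl4 in CH2Cl2 at −20 °C. This opens the oxirane at the benzylic carbon with sulfur and strips one carbonyl-chelated ortho MOM group, giving the β-benzylsulfanyl α-hydroxy ketone F4. The Cα–O bond is untouched, and the descriptor reads S only because sulfur raises the rank of the neighbouring carbon.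
  - The thiophilic salt AgBF4 in CH2Cl2 at 0 °C then ionises the C–S bond. The free 2'-phenol closes ring C to the 2,3-trans tri-MOM dihydroflavonol F5.
  - The robust closed ring system F5 is freed of its three MOM groups with dilute HCl in MeOH at rt, where no heat is needed to drive a cyclisation. This gives 15.

**Step 6 (asymmetric epoxidation of a crowded, hexasubstituted aroyl enone).**
- Risks: slow conversion and an ee below that seen for simple chalcones.
- Fallback: it sets out from 11 and returns at 12, and it replaces asymmetric catalysis by resolution.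
  - Plain Weitz–Scheffer epoxidation (30% aq. H2O2, NaOH, MeOH/THF, 0 °C to rt) is little affected by crowding and equally blind to the prenyl alkenes. It gives the racemic trans-epoxide, that is 12 together with its mirror image, the (2S,3R)-epoxy ketone F3.
  - The two are separated by preparative HPLC on an amylose tris(3,5-dimethylphenylcarbamate) phase, and pure 12 goes on to step 7.

**Step 1 (double C-prenylation).**
- Risks: a mixture of mono-, di- and geminally over-alkylated (dearomatised) products plus O-prenyl ethers, so that 4 is usually obtained in only about 35–45%. Compound 4 is also air-sensitive in base.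
- Fallback: it sets out from 1 and returns at 7, and it replaces phenolate alkylation by cross-coupling.
  - Iodinate 1 with N-iodosuccinimide (2.1 equiv, DMF, 0 °C) to 3,5-diiodo-2,4,6-trihydroxyacetophenone F1.
  - Protect all three phenols (NaH, MOMCl, DMF, 0 °C to rt) to 3,5-diiodo-2,4,6-tris(methoxymethoxy)acetophenone F2.
  - Attach both prenyl groups regiospecifically by a double Stille coupling with tributyl(3-methylbut-2-en-1-yl)stannane (2.5 equiv) and the zerovalent palladium complex Pd(PPh3)4 (10 mol%) in DMF at 90 °C. This gives 7 and bypasses steps 1 to 3.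

## Further compounds

F1 | step 1 | 3,5-diiodo-2,4,6-trihydroxyacetophenone | CC(=O)c1c(O)c(I)c(O)c(I)c1O
F2 | step 1 | 3,5-diiodo-2,4,6-tris(methoxymethoxy)acetophenone | CC(=O)c1c(OCOC)c(I)c(OCOC)c(I)c1OCOC
F3 | step 6 | [(2S,3R)-3-[4-(methoxymethoxy)phenyl]oxiran-2-yl][2,4,6-tris(methoxymethoxy)-3,5-bis(3-methylbut-2-en-1-yl)phenyl]methanone | O=C(c1c(OCOC)c(CC=C(C)C)c(OCOC)c(CC=C(C)C)c1OCOC)[C@H]2O[C@@H]2c3ccc(OCOC)cc3
F4 | step 7 | (2S)-3-(benzylsulfanyl)-2-hydroxy-1-[2-hydroxy-4,6-bis(methoxymethoxy)-3,5-bis(3-methylbut-2-en-1-yl)phenyl]-3-[4-(methoxymethoxy)phenyl]propan-1-one (C3 epimers) | O=C(c1c(O)c(CC=C(C)C)c(OCOC)c(CC=C(C)C)c1OCOC)[C@H](O)C(SCc2ccccc2)c3ccc(OCOC)cc3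
F5 | step 7 | (2R,3R)-3-hydroxy-5,7-bis(methoxymethoxy)-2-[4-(methoxymethoxy)phenyl]-6,8-bis(3-methylbut-2-en-1-yl)-2,3-dihydro-4H-chromen-4-one | CC(C)=CCc1c(OCOC)c(CC=C(C)C)c2c(c1OCOC)C(=O)[C@H](O)[C@@H](c1ccc(OCOC)cc1)O2
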